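Numbering used throughout: bicyclo[3.3.1]nonane C1 (tertiary carbinol), C2H2, C3 (N), C4 (CHOH), C5 (bridgehead CH), C6 (CHOH), C7/C8 (oxirane, ring C), C9 (ketone); ring A = C1-C2-C3-C4-C5-C9, ring B = C1-C9-C5-C6-C7-C8. Everything rests on the C4–C5 bond, part of a ketol whose C9 ketone can enolise only toward C5. Oxidising a primary alcohol to the C4 aldehyde triggers an aldol addition that closes ring A and sets C4 and C5 in one operation. The precursor is an epoxycyclohexanone (rings B and C complete) made from L-tyrosinol by dearomatisation; a temporary pyran ring desymmetrises the dienone and oxygenates C9. Cross-metathesis adds the keto chain last.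

Key step: step 6

Remark: all intermediates carry the atom labels of the target given above, and stereodescriptors quoted "in target labels" refer to these labels.
Assumption: the hydroxy carbonyl compounds 9 and 10 are written in their open forms, although ring–chain tautomerism will operate in solution.

Step 1
Reactants: 1 L-tyrosinol; 2 acryloyl chloride
Product: 3 N-acryloyl-L-tyrosinol
Conditions: NaHCO3, THF/H2O, 0 °C
Reagents that add atoms: none
Why: Schotten–Baumann N-acylation, in which the primary amine outcompetes the phenol and the alcohol for the acid chloride in bicarbonate-buffered water and the C3 stereocentre is not touched.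

Step 2
Reactants: 3 N-acryloyl-L-tyrosinol
Product: 5 symmetric p-quinol (C1 carbinol, C6 ketone, C9=C5 and C8=C7 enones), via hydroperoxide 4 (not isolated)
Conditions: O2 (1 atm), rose bengal (1 mol %), white LEDs, MeOH, 0 °C; then Me2S, 0 °C to 23 °C
Reagents that add atoms: dioxygen, O=O
Why: Dye-sensitised photooxygenation of a 4-alkylphenol (singlet-oxygen dearomatisation) places the hydroperoxide on the alkyl-bearing carbon C1 and leaves the electron-poor acrylamide alone, and dimethyl sulfide then reduces the O–O bond to a dienone in which C1 is not yet stereogenic.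

Step 3
Reactants: 5 symmetric p-quinol
Product: 6 bicyclic dienone with a pyran oxygen between C4H2 and C9
Conditions: PdCl2(MeCN)2 (10 mol %), CuCl (10 mol %), Na2HPO4 (0.5 equiv), O2 (1 atm), DME, 45 °C
Reagents that add atoms: none
Why: Wacker-type oxidative cyclisation of a hydroxy enone to a vinylogous ester, in which divalent palladium activates an enone C=C, the primary alcohol adds anti to C9 through a chair with the C3 amide equatorial (this picks one of the two diastereotopic enones and makes C1 stereogenic with its hydroxyl cis to the amide), and syn β-hydride elimination of H9 restores the C9=C5 double bond while oxygen and CuCl return zerovalent palladium to the divalent state.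

Step 4
Reactants: 6 bicyclic dienone
Product: 7 C7/C8 epoxy ketone, oxirane cis to the C1 hydroxyl
Conditions: t-BuOOH (1.5 equiv, decane), benzyltrimethylammonium hydroxide (10 mol %), THF, −20 °C to 0 °C
Reagents that add atoms: tert-butyl hydroperoxide, CC(C)(C)OO
Why: Weitz–Scheffer nucleophilic epoxidation, for which only the C7=C8 enone is electrophilic enough (C9=C5 is a deactivated vinylogous ester and the secondary acrylamide a poor acceptor) and in which hydrogen bonding of the peroxide to the C1 hydroxyl should deliver oxygen to the hydroxyl-bearing face.

Step 5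
Reactants: 7 epoxy ketone
Product: 9 keto triol (C9 ketone, C5H2, free C4H2OH), via enol ether carbinol 8 (not isolated)
Conditions: NaBH4, CeCl3·7H2O, MeOH, −78 °C; then 0.05 M aq. oxalic acid, THF, 0 °C
Reagents that add atoms: water, O
Why: Luche reduction followed by enol ether hydrolysis, in which hydride adds 1,2 to C6 anti to the neighbouring C7–O bond of the oxirane (Felkin–Anh) to give the carbinol cis to the epoxide, and dilute acid then protonates C5 and hydrates C9 to open the temporary pyran, the electron-withdrawing oxirane next to C6 slowing the competing allylic ionisation.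

Step 6
Reactants: 9 keto triol
Product: 11 bicyclo[3.3.1]nonanone acrylamide, via keto aldehyde 10 (not isolated)
Conditions: Cu(MeCN)4OTf (5 mol %), 2,2'-bipyridine (5 mol %), TEMPO (5 mol %), N-methylimidazole (10 mol %), air, MeCN, 23 °C; then DBU (20 mol %), 0 °C
Reagents that add atoms: none
Why: Copper/nitroxyl aerobic oxidation takes only the primary C4 alcohol to aldehyde 10, and DBU then enolises the C9 ketone, which can lose a proton only at C5 because C1 is quaternary, so a single enolate adds to the aldehyde. The closest known reaction is the intramolecular aldol addition of 3-(2-oxocyclohexyl)propanals to 2-hydroxybicyclo[3.3.1]nonan-9-ones, which is also the ring closure presumed in the biosynthesis of this skeleton. Ring A closes in a 6-(enolendo)-exo-trig mode. C5 is fixed by the tether, because the three-atom bridge can span C1 and C5 only on the ring B face that carries C2, the face opposite to the C1, C6 and oxirane oxygens. C4 is set in a chair-like, hydrogen-bonded transition state with the C3 amide equatorial and the aldehyde oxygen turned toward the enolate oxygen, which gives the axial carbinol cis to the amide, and the reversibility of the aldol should steer both the C4 ratio and any epimerisation at C3 toward this isomer. The step needs addition to outrun loss of the C6 hydroxyl from the enolate, which is secured by the poor leaving group, the low temperature and the fact that the product can no longer eliminate once C5 is a bridgehead.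

Step 7
Reactants: 12 hex-5-enenitrile; 13 pentylmagnesium bromide
Product: 15 undec-1-en-6-one, via magnesium ketimine 14 (not isolated)
Conditions: Et2O, 0 °C to reflux; then 2 M aq. HCl, 0 °C
Reagents that add atoms: water, O
Why: Grignard addition to a nitrile stops at the magnesium ketimine, so no tertiary alcohol can form, and acid hydrolysis then gives the ketone.

Step 8
Reactants: 11 bicyclo[3.3.1]nonanone acrylamide; 15 undec-1-en-6-one
Product: 16 target
Conditions: second-generation Hoveyda–Grubbs catalyst (5 mol %), 15 (3 equiv), CH2Cl2, 40 °C
Reagents that add atoms: none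
Why: Olefin cross-metathesis between an electron-poor acrylamide and an unhindered terminal alkene favours the cross product and gives the E enamide under thermodynamic control, while the hydroxyl groups, both ketones and the oxirane are tolerated by the ruthenium carbene.

Compound list
1 | L-tyrosinol, (S)-2-amino-3-(4-hydroxyphenyl)propan-1-ol | N[C@H](CO)Cc1ccc(O)cc1 | starting material
2 | acryloyl chloride | C=CC(=O)Cl | starting material
3 | N-acryloyl-L-tyrosinol, N-[(S)-1-hydroxy-3-(4-hydroxyphenyl)propan-2-yl]acrylamide | C=CC(=O)N[C@H](CO)Cc1ccc(O)cc1 | intermediate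
4 | hydroperoxide, N-[(S)-1-(1-hydroperoxy-4-oxocyclohexa-2,5-dien-1-yl)-3-hydroxypropan-2-yl]acrylamide | C=CC(=O)N[C@H](CO)CC1(OO)C=CC(=O)C=C1 | intermediate
5 | p-quinol, N-[(S)-1-hydroxy-3-(1-hydroxy-4-oxocyclohexa-2,5-dien-1-yl)propan-2-yl]acrylamide | C=CC(=O)N[C@H](CO)CC1(O)C=CC(=O)C=C1 | intermediate
6 | N-[(3S,4aS)-4a-hydroxy-7-oxo-2,3,4,4a-tetrahydro-7H-chromen-3-yl]acrylamide; pyran oxygen links C4H2 to C9, C9=C5 vinylogous ester, C7=C8 enone, C1-OH cis to the C3 amide, (1S,3S) in target labels | C=CC(=O)N[C@H]1C[C@@]2(O)C(OC1)=CC(=O)C=C2 | intermediate
7 | C7/C8 epoxide of 6, oxirane on the face of the C1 hydroxyl, (1S,3S,7R,8S) in target labels | C=CC(=O)N[C@H]1C[C@@]2(O)C(OC1)=CC(=O)[C@@H]3O[C@@H]32 | intermediate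
8 | enol ether carbinol: C6 ketone of 7 reduced to CHOH, with C1-OH, C6-OH and oxirane all on one face, (1S,3S,6S,7S,8S) in target labels | C=CC(=O)N[C@H]1C[C@@]2(O)C(OC1)=C[C@H](O)[C@@H]3O[C@@H]32 | intermediate
9 | keto triol: cyclohexanone ring B (C9 ketone, C5H2) with C1-OH, C6-OH and the C7/C8 oxirane on one face and CH2-CH(NHCOCH=CH2)-CH2OH at C1 on the other, (1S,3S,6S,7S,8S) in target labels | C=CC(=O)N[C@H](CO)C[C@@]1(O)C(=O)C[C@H](O)[C@@H]2O[C@@H]21 | intermediate
10 | keto aldehyde: as 9 with C4 oxidised to CHO | C=CC(=O)N[C@H](C=O)C[C@@]1(O)C(=O)C[C@H](O)[C@@H]2O[C@@H]21 | intermediate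
11 | N-[(1S,3S,4R,5S,6S,7S,8S)-7,8-epoxy-1,4,6-trihydroxy-9-oxobicyclo[3.3.1]nonan-3-yl]acrylamide | C=CC(=O)N[C@H]1C[C@@]2(O)C(=O)[C@H]([C@H](O)[C@@H]3O[C@@H]32)[C@H]1O | intermediate
12 | hex-5-enenitrile | C=CCCCC#N | starting material
13 | pentylmagnesium bromide | CCCCC[Mg]Br | starting material
14 | bromomagnesium ketimine of undec-1-en-6-one | C=CCCCC(=N[Mg]Br)CCCCC | intermediate
15 | undec-1-en-6-one | C=CCCCC(=O)CCCCC | intermediate
16 | (E)-N-[(1S,3S,4R,5S,6S,7S,8S)-7,8-epoxy-1,4,6-trihydroxy-9-oxobicyclo[3.3.1]nonan-3-yl]-7-oxododec-2-enamide | CCCCCC(=O)CCC/C=C/C(=O)N[C@H]1C[C@@]2(O)C(=O)[C@H]([C@H](O)[C@@H]3O[C@@H]32)[C@H]1O | target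

Total step count: 8. Longest linear sequence: 7 (steps 1 to 6 and 8).

Steps most likely to fail

Step 6. The enolate may lose the C6 hydroxyl by β-elimination before it adds. Ring B may open by retro-aldol cleavage. Ring–chain tautomerism may also hold the aldehyde back so that the aldol stalls. The fallback generates the C5 nucleophile by reduction instead of deprotonation. It sets out from 8, which is isolated after a bicarbonate work-up of the Luche reduction. N-bromosuccinimide in NaHCO3-buffered aqueous THF brominates C5 and hydrates C9 to give the α-bromo ketone F1. Copper/TEMPO aerobic oxidation of its primary alcohol gives the bromo keto aldehyde F2. SmI2 in THF at −78 °C then forms a samarium enolate that closes ring A in a chelated intramolecular Reformatsky reaction. The route is rejoined at 11.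

Step 3. Oxypalladation of the electron-poor alkene may be slow. The primary alcohol may be oxidised instead. Discrimination between the two diastereotopic enones may be weak. The fallback separates C–O bond formation from the oxidation and sets out from 5. A catalytic amount of K2CO3 in MeCN at 0 °C promotes the oxa-Michael cyclisation under kinetic control, through the same chair, to the saturated cis-fused adduct F3. Dehydrogenation with 2-iodoxybenzoic acid in DMSO at 65 °C then introduces the C9=C5 double bond. The route is rejoined at 6.

Step 5. During enol ether hydrolysis the new allylic hydroxyl may ionise, which would lead to enone transposition with loss of the C6 stereocentre. Hydride delivery may also show poor facial selectivity. The fallback accepts the transposition and reinstalls the C6 oxygen in the ring closure. It sets out from 7. NaBH4/CeCl3·7H2O followed by 1 M HCl gives the transposed epoxy enone F4, and copper/TEMPO aerobic oxidation gives the epoxy enone aldehyde F5. In aqueous K2CO3/THF at 0 °C, reversible conjugate addition of water at C6 is trapped by the aldol at C5. Oxygen and carbon should add trans-diaxially across the former double bond. The route is rejoined at 11.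

Further compounds
F1 | step 6 | α-bromo ketone: as 9 with bromine on C5, anti to the C6 hydroxyl | C=CC(=O)N[C@H](CO)C[C@@]1(O)C(=O)[C@H]([C@H](O)[C@@H]2O[C@@H]21)Br
F2 | step 6 | bromo keto aldehyde: as F1 with C4 oxidised to CHO | C=CC(=O)N[C@H](C=O)C[C@@]1(O)C(=O)[C@H]([C@H](O)[C@@H]2O[C@@H]21)Br
F3 | step 3 | saturated cis-fused oxa-Michael adduct: pyran oxygen on C9 trans to the C1 hydroxyl, C5H2, C7=C8 enone retained | C=CC(=O)N[C@H]1C[C@@]2(O)[C@@H](OC1)CC(=O)C=C2
F4 | step 5 | transposed epoxy enone: C9 ketone, C5=C6 alkene, C7/C8 oxirane cis to C1-OH, free C4H2OH | C=CC(=O)N[C@H](CO)C[C@@]1(O)C(=O)C=C[C@@H]2O[C@@H]21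
F5 | step 5 | epoxy enone aldehyde: as F4 with C4 oxidised to CHO | C=CC(=O)N[C@H](C=O)C[C@@]1(O)C(=O)C=C[C@@H]2O[C@@H]21
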